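The route disconnects the CH2–CH2 bridge of the propanoate chain between C2, the carbon next to the ester carbonyl, and C3, the benzylic carbon on the 3,4-dihydroxyphenyl ring. The key step exploits two features: C2 lies alpha to the ester carbonyl, so it can carry a removable carboxyl group (hexadecyl hydrogen malonate), and C3 is benzylic, so it can enter as the formyl carbon of 3,4-dihydroxybenzaldehyde. In one flask a Knoevenagel–Doebner condensation should join the two halves as a C2=C3 double bond and expel the activating carboxyl as CO2, and a hydrogenation should then bring the bridge to the saturated level. Neither phenol needs protection.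

Key step: step 2

Remark: the target has no stereocenter and no stereogenic double bond, so it is achiral and needs no stereocontrol; the E double bond of intermediate 6 is removed by the hydrogenation.

Step 1
Reactants: 1 Meldrum's acid (2,2-dimethyl-1,3-dioxane-4,6-dione); 2 1-hexadecanol
Product: 3 hexadecyl hydrogen malonate (3-(hexadecyloxy)-3-oxopropanoic acid)
Conditions: 1 (1.0 equiv), 2 (1.0 equiv), toluene, 110 °C; evaporate, use crude
Reagents that add atoms: none
Why: Alcoholysis of Meldrum's acid (ring-opening acyl substitution) should let the primary alcohol attack one activated acyl carbon, open the ring and release acetone, and should stop at the half-ester because the free carboxylic acid does not acylate a second alcohol.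

Step 2
Reactants: 3 hexadecyl hydrogen malonate; 4 3,4-dihydroxybenzaldehyde
Product: 7 hexadecyl 3-(3,4-dihydroxyphenyl)propanoate, via arylidene malonic half-ester 5 (not isolated), via hexadecyl (E)-caffeate 6 (not isolated)
Conditions: 3 (1.5 equiv), pyridine, piperidine (0.1 equiv), 60 °C, N2; then concentrate, EtOAc, 10% Pd/C, H2 (1 atm), rt, same flask
Reagents that add atoms: none
Why: Piperidine should convert aldehyde 4 into its iminium ion, which the enol of half-ester 3 attacks at C2; loss of the amine gives arylidene half-ester 5, whose free carboxyl group is expelled as CO2 in warm pyridine (amine addition at the benzylic carbon, then anti decarboxylative elimination) to leave the E-configured conjugated ester 6. Hydrogen on Pd/C then saturates the C2=C3 bond of 6 in the same flask and delivers 7. The closest known reaction type is the Knoevenagel condensation in its Doebner (Verley) modification with a malonic acid half-ester, followed by heterogeneous catalytic hydrogenation of a cinnamate ester. No ring is closed and no stereocenter is formed, and the geometry of the double bond in 5 and 6 has no consequence because that bond is reduced. The step needs C–C bond formation at the formyl group in the presence of two free phenols, which is secured because only the doubly activated C2–H of 3 is acidic enough to condense under amine catalysis and because phenols and carboxylate are not electrophiles; the excess of 3 covers its slow unproductive decarboxylation. It also needs reduction of the C=C bond alone, which is secured because the catechol ring, the alkyl ester and the aryl C–O bonds are inert to Pd/C at 1 atm and room temperature.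

Compound list
1 | Meldrum's acid (2,2-dimethyl-1,3-dioxane-4,6-dione) | CC1(C)OC(=O)CC(=O)O1 | starting material
2 | 1-hexadecanol (cetyl alcohol) | CCCCCCCCCCCCCCCCO | starting material
3 | hexadecyl hydrogen malonate (3-(hexadecyloxy)-3-oxopropanoic acid) | CCCCCCCCCCCCCCCCOC(=O)CC(=O)O | intermediate
4 | 3,4-dihydroxybenzaldehyde (protocatechualdehyde) | O=Cc1ccc(O)c(O)c1 | starting material
5 | 2-(3,4-dihydroxybenzylidene)malonic acid monohexadecyl ester (mixture of double-bond isomers, geometry not defined and lost on decarboxylation) | CCCCCCCCCCCCCCCCOC(=O)C(=Cc1ccc(O)c(O)c1)C(=O)O | intermediate
6 | hexadecyl (E)-3-(3,4-dihydroxyphenyl)prop-2-enoate (hexadecyl caffeate) | CCCCCCCCCCCCCCCCOC(=O)/C=C/c1ccc(O)c(O)c1 | intermediate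
7 | hexadecyl 3-(3,4-dihydroxyphenyl)propanoate | CCCCCCCCCCCCCCCCOC(=O)CCc1ccc(O)c(O)c1 | target

Total step count: 2
Longest linear sequence: 2 steps (1 and 2 to 3, then 3 and 4 to 7)

Steps most likely to fail (the route has only two steps, so both are ranked, the riskier first):

1. Step 2 (key step). The condensation may stall, because deprotonation of the 4-hydroxyl by the amine base turns the formyl group into a poorly electrophilic vinylogous carboxylate while 3 is consumed by unproductive decarboxylation. In the second stage, amine residues may slow the palladium surface and leave the reduction incomplete. The fallback sets out from 4 and reverses the order of events, with the C–C bond and the reduction first and the hexadecyl ester last. Aldehyde 4, Meldrum's acid 1 and Hantzsch ester (diethyl 2,6-dimethyl-1,4-dihydropyridine-3,5-dicarboxylate) with catalytic L-proline in ethanol at room temperature should give 5-(3,4-dihydroxybenzyl)-2,2-dimethyl-1,3-dioxane-4,6-dione F1 by tandem Knoevenagel condensation and hydride transfer to the arylidene intermediate. Heating F1 with 1-hexadecanol 2 in pyridine with catalytic copper powder should open the dioxanedione ring, release acetone and decarboxylate the resulting half-ester, so that the sequence comes back to the route at the target 7.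

2. Step 1. Prolonged heating may decarboxylate 3 to hexadecyl acetate, and incomplete alcoholysis may carry Meldrum's acid into step 2, where it would compete for the aldehyde. The fallback sets out from 2 and builds the half-ester by orthogonal ester protection instead of ring opening. Steglich esterification of 2 with mono-tert-butyl malonate (3-(tert-butoxy)-3-oxopropanoic acid), DCC and catalytic DMAP in CH2Cl2 at 0 °C to room temperature should give tert-butyl hexadecyl malonate F2. Cleavage of the tert-butyl ester with TFA in CH2Cl2 at room temperature, with loss of isobutene, should bring the sequence back to the route at 3.

Further compounds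
F1 | step 2 | 5-(3,4-dihydroxybenzyl)-2,2-dimethyl-1,3-dioxane-4,6-dione | CC1(C)OC(=O)C(Cc2ccc(O)c(O)c2)C(=O)O1
F2 | step 1 | tert-butyl hexadecyl malonate | CCCCCCCCCCCCCCCCOC(=O)CC(=O)OC(C)(C)C
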